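If we want the share of mono adduct at the end of a flask, we must know how fast mono adduct is still falling late in that flask.

| flask | substrate | coupling partner | remark | time |
|---|---|---|---|---|
| theta | 0.30 M | 0.39 M | run made earlier |  |
| epsilon | 0.30 M | 0.26 M | run made earlier |  |
| beta | 0.30 M | 0.58 M | run made earlier |  |
| midnight | 0.30 M | 0.390 M (fed, over 3.0 min) | all else is in the flask from the start; the feed brings no volume worth counting | 15 min |
| noon | 0.30 M (fed, over 3.0 min) | 0.390 M | all else is in the flask from the start; the feed brings no volume worth counting | 15 min |
| spring | 0.30 M | 0.390 M | everything together at the start | 15 min |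
| winter | 0.30 M | 0.390 M (in portions, 3, over 3.0 min) | first portion at the start, last at 3.0 min | 15 min |

| run | time / min | mono adduct / % | double product / % | substrate / % |
|---|---|---|---|---|
| theta | 0.667 | 14.3 | 2.3 | 36.7 |
| theta | 1.33 | 12.5 | 5.9 | 18.9 |
| theta | 2.00 | 10.0 | 8.3 | 13.3 |
| theta | 3.00 | 6.3 | 10.9 | 7.9 |
| theta | 5.00 | 5.1 | 13.6 | 4.4 |
| theta | 10.0 | 0 | 14.9 | 0 |
| epsilon | 0.833 | 10.9 | 0.2 | 32.7 |
| epsilon | 2.50 | 9.9 | 3.7 | 11.4 |
| epsilon | 4.00 | 6.9 | 6.4 | 7.4 |
| epsilon | 6.00 | 5.6 | 10.1 | 4.8 |
| epsilon | 10.0 | 3.7 | 10.8 | 3.4 |
| epsilon | 12.0 | 4.2 | 10.7 | 1.3 |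
| beta | 1.00 | 12.2 | 7.5 | 19.2 |
| beta | 1.50 | 11.9 | 10.5 | 12.9 |
| beta | 2.50 | 5.7 | 14.5 | 5.8 |
| beta | 4.00 | 3.1 | 19.9 | 2.5 |
| beta | 8.00 | 0.3 | 18.2 | 0 |
| beta | 12.0 | 0.6 | 19.5 | 0.4 |

(standard deviation of a reading: 1 percentage point)



1. the flask that comes out highest in share of mono adduct in mono adduct plus double product, or "all alike" when all lie within 1.5 percentage points (midnight / noon / spring / winter / all alike)
2. share of mono adduct in mono adduct plus double product at the end, midnight
3. share of mono adduct in mono adduct plus double product at the end, noon
4. share of mono adduct in mono adduct plus double product at the end, spring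
5. share of mono adduct in mono adduct plus double product at the end, winter

**Fastest rung.** In theta, substrate is down to 36.7% by 0.667 min, which gives a first half-life near 0.461 min.

**Middle rung.** In epsilon, mono adduct reads 3.7% at 10.0 min and 4.2% at 12.0 min, with a scatter of 1 percentage point, so the tail there is slow, but we can read no end to it. As a rough working guess, not a reading, we let each flask take about the 0.26 M of coupling partner that epsilon was charged with. Beta then keeps about 0.320 M, and there substrate plus mono adduct fall together at 0.595 min⁻¹. We take this pace as pseudo-first-order, proportional to [coupling partner]. As a first pass, the charged 0.390 M gives a time of 1.38 min, slower than the fastest rung, so we suppose an unseen early loss of substrate, steeper than first order in [substrate].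

**Slowest rung.** Now we put that answer back. The guessed uptake leaves spring about 0.130 M of coupling partner, and at this level the tail lifetime, the time in which substrate and mono adduct fall by a factor e, is 4.14 min. Theta has the charges of spring and shows 5.1% of mono adduct at 5.00 min, so we expect 0.454% at 15 min. Against 14.9% of double product, that is a share of 2.96% in spring.

**The feeds.** In noon, substrate enters over 3.0 min, longer than its early half-life, so [substrate] stays lower, the unseen loss shrinks, more coupling partner is taken, and the tail lengthens. Midnight should do the reverse. We therefore rank noon, spring, winter, midnight.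

**The forecast.** It says midnight, with 6.5% for midnight, 3% for noon, 4.5% for spring and 5% for winter: “Feeding partner keeps it scarce early, so mono survives slightly longer at midnight”. Our ranking differs from it at the top.

**The result.** The highest share stands in noon, at 7.79%, with 1.98% in spring, 0.417% in winter and 0.253% in midnight.

    2 substrate → self-condensation product (k = 0.0450 M⁻¹ s⁻¹)
    coupling partner + mono adduct → over-reaction product (k = 0.0490 M⁻¹ s⁻¹)
    coupling partner + other mono adduct → double product (k = 0.0420 M⁻¹ s⁻¹)
    coupling partner + mono adduct → double product (k = 0.0120 M⁻¹ s⁻¹)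
    substrate + coupling partner → mono adduct (k = 0.0270 M⁻¹ s⁻¹)
    substrate + coupling partner → other mono adduct (k = 0.00550 M⁻¹ s⁻¹)

With the coupling partner left at 15.0 min, the tail lifetime is 8.95 min in noon, longer than the 2.33 min in midnight. The neighbouring midnight flask, read at 6.0 min, holds 1.43% of mono adduct, and that lifetime carries this to 0.0300% at 15 min, where midnight holds 0.0223%.

The runs were generated by integration from invented constants; scatter was added.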